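- the flask that comes out highest in amount of ring, in percent of the starting material charged, or "all alike" when all lie within 1.5 percentage points (alder / maple / all alike)
- ring at the end, in percent of the starting material charged, alder
- ring at the end, in percent of the starting material charged, maple

| flask | starting material | activator | protic impurity | temperature | remark | time |
|---|---|---|---|---|---|---|
| zeta | 6.7 mM | 2 equiv | 5 mM | 10 °C | run made earlier |  |
| alpha | 15 mM | 2 equiv | 5 mM | 21 °C | run made earlier |  |
| epsilon | 10 mM | 2 equiv | 2.5 mM | 10 °C | run made earlier |  |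
| alder | 10 mM | 2.00 equiv | 5.00 mM | 5 °C |  | 6.0 min |
| maple | 10 mM | 2.00 equiv | 5.00 mM | 25 °C |  | 6.0 min |

| run | time / min | ring / % | starting material / % |
|---|---|---|---|
| zeta | 0.667 | 1.2 | 30.4 |
| zeta | 1.33 | 3.3 | 11.0 |
| zeta | 2.00 | 6.1 | 5.6 |
| zeta | 3.00 | 9.4 | 3.3 |
| zeta | 4.00 | 11.7 | 2.9 |
| zeta | 5.00 | 13.9 | 1.3 |
| alpha | 0.333 | 4.6 | 14.7 |
| alpha | 0.667 | 9.3 | 4.6 |
| alpha | 0.833 | 12.1 | 4.4 |
| alpha | 1.33 | 17.3 | 2.6 |
| alpha | 2.00 | 23.7 | 2.6 |
| alpha | 2.50 | 26.8 | 2.1 |
| epsilon | 1.00 | 3.8 | 18.3 |
| epsilon | 2.00 | 7.5 | 4.5 |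
| epsilon | 3.00 | 11.7 | 3.2 |
| epsilon | 4.00 | 14.6 | 2.1 |
| epsilon | 5.00 | 18.7 | 2.3 |

(readings scatter by 0.5 percentage points)

1. Start from 16.5 min, the closing time τ: the time constant with which ring climbs towards the ceiling of the next step, here in the epsilon run at 10 °C. Read it from the ring readings at 2.00 min and 5.00 min, taken after starting material has fallen to 4.5%.

2. Follow one molecule of starting material. At the first fork, assume protic impurity removes it mole for mole, so the ceiling is 1 − c(protic impurity)/c(starting material): 75.0% in epsilon, 50.0% in alder and maple. At the second fork, take its chance of closing within time t as 1 − exp(−t/τ), a first-order relaxation.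

3. Repeat the reading on alpha: τ is 4.61 min at 21 °C. Draw ln τ as a straight line in temperature. That line credits temperature with the change, though alpha's charges differ from epsilon's too. This gives 29.5 min for alder and 2.90 min for maple.

4. Solve two extremes. On my curve, with τ far longer than the run, ring follows the line ceiling × t/τ; with τ far shorter, ring equals the ceiling. Alder lies near the first, since 6.0 min is shorter than its τ: t/τ is 0.203, and my curve gives 9.19%. Maple leans to the second, with t/τ at 2.07, and my curve gives 43.7%.

5. The forecast names maple, with 9% (6% to 12.5%) for alder and 36% (28% to 45%) for maple, “allowing for the extra loss seen in alpha”. Its maple figure stands below my curve.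

6. The simulation puts maple highest.

    activated form → ring (k = 0.0200 s⁻¹, Ea = 77.0 kJ mol⁻¹)
    2 starting material → self-condensation product (k = 1.70 L mol⁻¹ s⁻¹, Ea = 44.0 kJ mol⁻¹)
    starting material + activator → activated form (k = 1.70 L mol⁻¹ s⁻¹, Ea = 53.0 kJ mol⁻¹)
    starting material ⇌ dormant form (K = 2.70, k = 0.0440 s⁻¹, Ea = 75.0 kJ mol⁻¹, ΔH = −31.0 kJ mol⁻¹)
    starting material + activated form → open dimer (k = 3.60 L mol⁻¹ s⁻¹, Ea = 44.0 kJ mol⁻¹)
    starting material + protic impurity → quenched substrate (k = 7.00 L mol⁻¹ s⁻¹, Ea = 57.0 kJ mol⁻¹)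
    (constants at 25 °C)

7. Maple gives 39.2% ring and alder 12.3%. At 6.00 min maple holds 1.01% activated form, less than the 13.4% in alder. Now apply τ to the maple charge kept at 0 °C: τ comes to 52.8 min, t/τ to 0.114, and the curve to 5.37%. That flask, lower than alder, gives 7.09% ring.

(Readings and results stem from a simulated flask on assumed constants; noise was put on by code.)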